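The γ-pyranone ring (O1–C2–C3–C4–C4a–C8a) of the 5,7-dimethoxychromone is cut at C4a–C4, C4–C3 and O1–C2. C4 and its oxygen come from carbon monoxide, C2–C3 from a terminal alkyne that already carries the complete, stereodefined side chain, and O1/C8a/C4a from an ortho-iodophenol. One palladium-catalysed carbonylative alkyne annulation in diethylamine therefore joins arene, carbonyl and chain and closes the ring. Its precursors are 2-iodo-3,5-dimethoxyphenol and ethyl (S)-3-silyloxynon-8-ynoate, whose carbinol stereocentre is set beforehand by enzymatic reduction of a β-keto ester. Saponification and acidic desilylation in one pot then release the hydroxy acid.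

Key step: step 5

Remark: carbon monoxide is counted as a numbered reactant (9), and the ketoreductase of step 3 is assumed to be the (S)-selective member of a commercial enzyme panel, its sense to be confirmed by Mosher ester analysis of 7 before scale-up.

Step 1
Reactants: 1 3,5-dimethoxyphenol
Product: 2 2-iodo-3,5-dimethoxyphenol
Conditions: NIS (1.0 equiv), CH2Cl2, −20 → 0 °C, dark
Reagents that add atoms: N-iodosuccinimide, O=C1CCC(=O)N1I
Why: Electrophilic aromatic iodination should go mainly to C2/C6, the two equivalent positions ortho to the hydroxyl and ortho/para to the methoxy groups, because C4 is wedged between two methoxy groups, and one equivalent of NIS at low temperature should limit a second iodination.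

Step 2
Reactants: 3 hept-6-ynoic acid; 4 potassium ethyl malonate
Product: 6 ethyl 3-oxonon-8-ynoate, via hept-6-ynoyl imidazolide 5 (not isolated)
Conditions: CDI (1.1 equiv), THF, rt; then 4/MgCl2/Et3N pre-stirred in MeCN, rt → 40 °C; 1 M HCl work-up
Reagents that add atoms: none
Why: Masamune–Brooks homologation, in which the magnesium-chelated malonate half-ester is C-acylated by the acyl imidazolide and decarboxylates on acidification to the β-keto ester, under conditions too weakly basic to touch the terminal alkyne.

Step 3
Reactants: 6 ethyl 3-oxonon-8-ynoate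
Product: 7 ethyl (S)-3-hydroxynon-8-ynoate
Conditions: (S)-selective ketoreductase, NADP+ (cat.), i-PrOH (15% v/v), phosphate buffer pH 7.0, MgSO4 (2 mM), 30 °C
Reagents that add atoms: none
Why: Enzymatic asymmetric ketone reduction, in which the enzyme pocket directs NADPH hydride to the Re face of the C3 carbonyl and so sets the S carbinol centre by catalyst control, with isopropanol recycling the cofactor and the alkyne and ester untouched (a metal/H2 hydrogenation would endanger the alkyne).

Step 4
Reactants: 7 ethyl (S)-3-hydroxynon-8-ynoate
Product: 8 ethyl (S)-3-[(tert-butyldimethylsilyl)oxy]non-8-ynoate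
Conditions: TBSCl (1.2 equiv), imidazole (2.5 equiv), DMF, 0 °C → rt
Reagents that add atoms: tert-butyldimethylsilyl chloride, CC(C)(C)[Si](C)(C)Cl
Why: Imidazole-promoted O-silylation of a secondary alcohol breaks no bond at the stereocentre, so the S configuration is retained, and it masks the hydroxyl against acylation in the carbonylation.

Step 5
Reactants: 2 2-iodo-3,5-dimethoxyphenol; 8 ethyl (S)-3-[(tert-butyldimethylsilyl)oxy]non-8-ynoate (1.2 equiv); 9 carbon monoxide
Product: 12 ethyl (S)-3-[(tert-butyldimethylsilyl)oxy]-7-(5,7-dimethoxy-4-oxo-4H-chromen-2-yl)heptanoate, via aryl ynone 10 (not isolated), via diethylamino enone 11 (not isolated)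
Conditions: PdCl2(dppf) (5 mol %), CO (20 atm), Et2NH (solvent), 100 °C, autoclave
Reagents that add atoms: none
Why: Pd(0) inserts into the C–I bond of 2, the resulting electron-rich, doubly ortho-flanked aryl–palladium takes up CO to an aroyl–palladium, and this is alkynylated by 8 (deprotonated at palladium by the amine) to release ynone 10 on reductive elimination, which forms C4a–C4 and C4–C3. Diethylamine then adds in conjugate fashion to 10 to give enaminone 11, and the phenol oxygen attacks the amine-bearing carbon and expels diethylamine, which forms O1–C2. This is the known carbonylative Sonogashira annulation of ortho-iodophenols and terminal alkynes to 2-substituted chromones. The single ring closed, the pyranone O1–C2–C3–C4–C4a–C8a, closes by 6-endo-trig addition–elimination at C2. No stereocentre is created, and the silyloxy-bearing carbon of the chain lies far from every reacting atom and should keep its S configuration. The step needs carbonylative over direct coupling, which CO pressure, the copper-free catalyst and the hindered electron-rich aryl–palladium should secure, and chromone over aurone (5-exo) closure, which the amine solvent should secure because enaminone 11 can only close at C2.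

Step 6
Reactants: 12 ethyl (S)-3-[(tert-butyldimethylsilyl)oxy]-7-(5,7-dimethoxy-4-oxo-4H-chromen-2-yl)heptanoate
Product: 14 (S)-7-(5,7-dimethoxy-4-oxo-4H-chromen-2-yl)-3-hydroxyheptanoic acid (penithochromone P), via silyloxy acid 13 (not isolated)
Conditions: LiOH·H2O (3 equiv), THF/H2O 3:1, 0 °C → rt; then 3 M HCl to pH ≤ 1, rt
Reagents that add atoms: lithium hydroxide, [Li+].[OH-]
Why: Ester saponification is run while the carbinol oxygen is still silylated, so no free alkoxide can start a retro-aldol; the acid quench then frees the carboxylic acid, recloses any pyranone that hydroxide opened reversibly and hydrolyses the secondary silyl ether at Si–O, all without breaking a bond at the stereocentre.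

Compound list
1 | 3,5-dimethoxyphenol | COc1cc(O)cc(OC)c1 | starting material
2 | 2-iodo-3,5-dimethoxyphenol | COc1cc(O)c(I)c(OC)c1 | intermediate
3 | hept-6-ynoic acid | C#CCCCCC(=O)O | starting material
4 | potassium ethyl malonate (potassium 3-ethoxy-3-oxopropanoate) | CCOC(=O)CC(=O)[O-].[K+] | starting material
5 | 1-(1H-imidazol-1-yl)hept-6-yn-1-one (hept-6-ynoyl imidazolide, formed in the flask) | C#CCCCCC(=O)n1ccnc1 | intermediate
6 | ethyl 3-oxonon-8-ynoate | C#CCCCCC(=O)CC(=O)OCC | intermediate
7 | ethyl (S)-3-hydroxynon-8-ynoate | C#CCCCC[C@H](O)CC(=O)OCC | intermediate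
8 | ethyl (S)-3-[(tert-butyldimethylsilyl)oxy]non-8-ynoate | C#CCCCC[C@H](O[Si](C)(C)C(C)(C)C)CC(=O)OCC | intermediate
9 | carbon monoxide | [C-]#[O+] | starting material
10 | ethyl (S)-3-[(tert-butyldimethylsilyl)oxy]-10-(2-hydroxy-4,6-dimethoxyphenyl)-10-oxodec-8-ynoate (aryl ynone, formed in the flask) | COc1cc(O)c(C(=O)C#CCCCC[C@H](O[Si](C)(C)C(C)(C)C)CC(=O)OCC)c(OC)c1 | intermediate
11 | ethyl (S,E)-3-[(tert-butyldimethylsilyl)oxy]-8-(diethylamino)-10-(2-hydroxy-4,6-dimethoxyphenyl)-10-oxodec-8-enoate (diethylamino enone, formed in the flask) | COc1cc(O)c(C(=O)/C=C(/N(CC)CC)CCCC[C@H](O[Si](C)(C)C(C)(C)C)CC(=O)OCC)c(OC)c1 | intermediate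
12 | ethyl (S)-3-[(tert-butyldimethylsilyl)oxy]-7-(5,7-dimethoxy-4-oxo-4H-chromen-2-yl)heptanoate | COc1cc(OC)c2c(=O)cc(CCCC[C@H](O[Si](C)(C)C(C)(C)C)CC(=O)OCC)oc2c1 | intermediate
13 | (S)-3-[(tert-butyldimethylsilyl)oxy]-7-(5,7-dimethoxy-4-oxo-4H-chromen-2-yl)heptanoic acid (silyloxy acid, lithium salt before acidification, formed in the flask) | COc1cc(OC)c2c(=O)cc(CCCC[C@H](O[Si](C)(C)C(C)(C)C)CC(=O)O)oc2c1 | intermediate
14 | (S)-7-(5,7-dimethoxy-4-oxo-4H-chromen-2-yl)-3-hydroxyheptanoic acid (penithochromone P) | COc1cc(OC)c2c(=O)cc(CCCC[C@H](O)CC(=O)O)oc2c1 | target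

Total step count: 6.
Longest linear sequence: 5 steps (steps 2–6, from hept-6-ynoic acid 3 through 6, 7, 8 and 12 to 14).

Steps most likely to fail

Step 5. Three things may go wrong.
- The amine may capture the aroyl–palladium and give an amide.
- Coupling may occur before CO uptake and be followed by benzofuran closure.
- Oxidative addition at the doubly ortho-substituted C–I bond may be sluggish.

Fallback, setting out from alkyne 8 and returning at 12: the carbonyl carbon is brought in as an aroyl chloride instead of CO. Purchased 2-hydroxy-4,6-dimethoxybenzoic acid is acetylated (Ac2O, pyridine) to 2-acetoxy-4,6-dimethoxybenzoic acid F1. This is converted with 1-chloro-N,N,2-trimethylpropenylamine (CH2Cl2, rt) into 2-acetoxy-4,6-dimethoxybenzoyl chloride F2. Acyl Sonogashira coupling of F2 with 8 (PdCl2(PPh3)2, CuI, Et3N, THF, rt) should give ethyl (S)-10-(2-acetoxy-4,6-dimethoxyphenyl)-3-[(tert-butyldimethylsilyl)oxy]-10-oxodec-8-ynoate F3. Diethylamine in ethanol (rt → 50 °C) then cleaves the aryl acetate to give 10, which should pass through 11 to 12.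

Step 3. The available enzymes may give insufficient enantioselectivity or the wrong sense on this long-chain substrate, or conversion may stall through poor substrate solubility.

Fallback, setting out from acid 3 and returning at 7: the carbinol is built by an auxiliary-controlled acetate aldol instead of a reduction. Acid 3 is activated with CDI (through 5) and treated with MeNH(OMe)·HCl to give N-methoxy-N-methylhept-6-ynamide F4. DIBAL-H (THF, −78 °C) reduces this to hept-6-ynal F5. The titanium enolate of (S)-3-acetyl-4-isopropyl-1,3-thiazolidine-2-thione (TiCl4, i-Pr2NEt, CH2Cl2, −78 °C; Nagao acetate aldol) is added to F5. Through the chelated transition state this is expected to give (S)-3-hydroxy-1-[(S)-4-isopropyl-2-thioxo-1,3-thiazolidin-3-yl]non-8-yn-1-one F6. The minor diastereomer is removable by chromatography, and the carbinol configuration is to be checked before proceeding. Ethanolysis (EtOH, imidazole, rt) displaces the auxiliary and should give 7.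

Step 1. Iodination may compete at C4, para to the hydroxyl, and a second iodination may occur.

Fallback, setting out from 1 and returning at 2: orientation is handed to the two methoxy groups by masking the phenol. Acetylation (Ac2O, Et3N, DMAP, CH2Cl2) gives 3,5-dimethoxyphenyl acetate F7. Iodination (NIS, cat. TFA, MeCN, rt) should then go to the position ortho/para to the methoxy groups, as usual for 5-substituted 1,3-dimethoxybenzenes, and give 2-iodo-3,5-dimethoxyphenyl acetate F8. Methanolysis (K2CO3, MeOH, 0 °C) should release 2.

Further compounds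
F1 | step 5 | 2-acetoxy-4,6-dimethoxybenzoic acid | COc1cc(OC)c(C(=O)O)c(OC(C)=O)c1
F2 | step 5 | 2-acetoxy-4,6-dimethoxybenzoyl chloride | COc1cc(OC)c(C(=O)Cl)c(OC(C)=O)c1
F3 | step 5 | ethyl (S)-10-(2-acetoxy-4,6-dimethoxyphenyl)-3-[(tert-butyldimethylsilyl)oxy]-10-oxodec-8-ynoate | COc1cc(OC)c(C(=O)C#CCCCC[C@H](O[Si](C)(C)C(C)(C)C)CC(=O)OCC)c(OC(C)=O)c1
F4 | step 3 | N-methoxy-N-methylhept-6-ynamide | C#CCCCCC(=O)N(C)OC
F5 | step 3 | hept-6-ynal | C#CCCCCC=O
F6 | step 3 | (S)-3-hydroxy-1-[(S)-4-isopropyl-2-thioxo-1,3-thiazolidin-3-yl]non-8-yn-1-one | C#CCCCC[C@H](O)CC(=O)N1[C@@H](C(C)C)CSC1=S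
F7 | step 1 | 3,5-dimethoxyphenyl acetate | COc1cc(OC)cc(OC(C)=O)c1
F8 | step 1 | 2-iodo-3,5-dimethoxyphenyl acetate | COc1cc(OC)c(I)c(OC(C)=O)c1
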